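Ring C of the naphthalenediol half (C1' biaryl carbon, C2'–CH3, C3'–H, C4'–OH, C4a', C8a') is disconnected at C1'–C2' and C2'–C3'. C2', the carbon that carries the methyl group, is flanked only by C1' and C3', so deleting it contracts ring C to the five-membered ring of an indene fused to ring D. In one operation chloro(methyl)carbene adds to the C1'=C3' alkene and the chlorocyclopropane opens. This inserts C2' with its methyl group, aromatises ring C and creates the crowded biaryl axis last. The precursor is a racemic 3-aryl-1-silyloxyindene. Its naphthyl A group (2-benzyloxy-4,5-dimethoxy-7-methylnaphthalen-1-yl) is attached beforehand by carbonyl addition to an indanone.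

Key step: step 17

Assumption: the target string gives no descriptor for the C1–C1' axis, so the biaryl is made as the racemate; every stereocentre on the way is racemic and one enantiomer is drawn.
Labels: primed atoms belong to the naphthalenediol half (C5' OMe, C6' OH; ring D = C4a', C5' to C8', C8a'). Unprimed atoms belong to naphthyl A.
Design note: the benzyl ethers never meet strong acid. From 27 onward no strong or amine base is used, because the C4'–H of a 1-silyloxyindene is acidic enough for a 1,3-proton shift to the silyl enol ether isomer.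

Step 1
Reactants: 1 3-methoxy-5-methylphenol
Product: 2 3-methoxy-5-methylphenyl isopropylcarbamate
Conditions: i-PrNCO, Et3N (cat.), CH2Cl2, rt
Reagents that add atoms: isopropyl isocyanate, CC(C)N=C=O
Why: Base-catalysed carbamoylation of the phenol by the isocyanate installs a strong ortho director that can later be removed without acid or hydride.

Step 2
Reactants: 2 3-methoxy-5-methylphenyl isopropylcarbamate
Product: 5 3-methoxy-5-methyl-2-(trimethylsilyl)phenyl isopropylcarbamate, via N-silyl carbamate 3 (not isolated), via doubly silylated carbamate 4 (not isolated)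
Conditions: TBSOTf, TMEDA, Et2O, 0 °C to rt; n-BuLi, TMEDA, −78 °C; TMSCl, −78 °C to rt; aq. NaHSO4
Reagents that add atoms: chlorotrimethylsilane, C[Si](C)(C)Cl (the silyl group of TBSOTf, CC(C)(C)[Si](C)(C)OS(=O)(=O)C(F)(F)F, is carried by 3 and 4 only)
Why: Directed ortho-metalation after transient N-silylation: the C–H between the carbamate and methoxy groups is activated by both directors, so lithiation and silyl quench should occur only there, and the N-silyl group is hydrolysed on acidic work-up.

Step 3
Reactants: 5 3-methoxy-5-methyl-2-(trimethylsilyl)phenyl isopropylcarbamate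
Product: 7 3-methoxy-5-methyl-2-(trimethylsilyl)phenyl trifluoromethanesulfonate, via silylphenol 6 (not isolated)
Conditions: DBU, Et2NH, MeCN, 40 °C; then PhNTf2, rt
Reagents that add atoms: N-phenylbis(trifluoromethanesulfonimide), O=S(=O)(N(c1ccccc1)S(=O)(=O)C(F)(F)F)C(F)(F)F
Why: E1cB cleavage of the secondary carbamate (the isocyanate is scavenged by Et2NH) frees the phenoxide, which is triflated in the same flask, the usual way to an o-silylaryl triflate aryne precursor.

Step 4
Reactants: 7 3-methoxy-5-methyl-2-(trimethylsilyl)phenyl trifluoromethanesulfonate; 8 methyl acetoacetate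
Product: 10 methyl 2-(2-acetyl-3-methoxy-5-methylphenyl)acetate, via 3-methoxy-5-methylbenzyne 9 (not isolated)
Conditions: CsF, MeCN, 80 °C
Reagents that add atoms: none
Why: Aryne acyl-alkylation (formal insertion into the C–C bond of a β-ketoester): the enolate carbon attacks the aryne carbon remote from OMe, the aryl anion next to OMe closes onto the ketone, and fragmentation leaves the acetyl group beside OMe and CH2CO2Me on the other carbon.

Step 5
Reactants: 10 methyl 2-(2-acetyl-3-methoxy-5-methylphenyl)acetate
Product: 11 8-methoxy-6-methylnaphthalene-1,3-diol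
Conditions: KOt-Bu (2.5 equiv), THF, 0 °C to rt, Ar; degassed 1 M HCl
Reagents that add atoms: none
Why: Intramolecular Claisen (Dieckmann-type) condensation of the methyl ketone enolate onto the ester is driven by aromatisation to the naphthalenediol, and oxygen is excluded because the naphtholate autoxidises.

Step 6
Reactants: 11 8-methoxy-6-methylnaphthalene-1,3-diol
Product: 12 3-(benzyloxy)-8-methoxy-6-methylnaphthalen-1-ol
Conditions: BnBr (1.0 equiv), K2CO3 (1.1 equiv), DMF, 0 °C to rt, Ar
Reagents that add atoms: benzyl bromide, BrCc1ccccc1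
Why: Williamson etherification with one equivalent of halide: the C1 hydroxyl is hindered and held in a peri hydrogen bond to the C8 methoxy oxygen, so the free C3 hydroxyl should ionise and be O-benzylated first in a dipolar aprotic solvent.

Step 7
Reactants: 12 3-(benzyloxy)-8-methoxy-6-methylnaphthalen-1-ol
Product: 13 3-(benzyloxy)-1,8-dimethoxy-6-methylnaphthalene
Conditions: NaH, MeI, DMF, 0 °C to rt
Reagents that add atoms: iodomethane, CI
Why: Williamson methylation through the sodium salt overcomes the peri hydrogen bond and supplies the second methoxy group of naphthyl A, which the annulation does not deliver.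

Step 8
Reactants: 13 3-(benzyloxy)-1,8-dimethoxy-6-methylnaphthalene
Product: 14 2-(benzyloxy)-1-bromo-4,5-dimethoxy-7-methylnaphthalene
Conditions: NBS (1.0 equiv), MeCN, −20 °C, dark
Reagents that add atoms: N-bromosuccinimide, O=C1CCC(=O)N1Br
Why: Electrophilic aromatic bromination goes to the α-position that is ortho to OBn and para to OMe, the most activated site of the more electron-rich ring, as is usual for 1,3-dialkoxynaphthalenes.

Step 9
Reactants: 15 2,3-dihydroxybenzaldehyde
Product: 16 3-(benzyloxy)-2-hydroxybenzaldehyde
Conditions: NaH (2.1 equiv), DMSO, 20 °C; BnBr (1.0 equiv); aq. HCl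
Reagents that add atoms: benzyl bromide, BrCc1ccccc1
Why: Regioselective Williamson alkylation of the catechol dianion: the 2-phenoxide is delocalised into the ortho formyl group and is the weaker nucleophile, so the single equivalent of halide should be taken up by the 3-phenoxide.

Step 10
Reactants: 16 3-(benzyloxy)-2-hydroxybenzaldehyde
Product: 17 3-(benzyloxy)-2-methoxybenzaldehyde
Conditions: MeI, K2CO3, DMF, rt
Reagents that add atoms: iodomethane, CI
Why: Williamson methylation of the remaining, acidic salicylaldehyde-type hydroxyl is routine and touches neither the aldehyde nor the benzyl ether.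

Step 11
Reactants: 17 3-(benzyloxy)-2-methoxybenzaldehyde
Product: 18 3-(benzyloxy)-6-bromo-2-methoxybenzaldehyde
Conditions: NBS, DMF, rt
Reagents that add atoms: N-bromosuccinimide, O=C1CCC(=O)N1Br
Why: Electrophilic aromatic bromination: the 2-methoxy group is twisted out of conjugation by its two neighbours, so the 3-benzyloxy group directs to its open para position C6, the known outcome for 2,3-dialkoxybenzaldehydes under these conditions.

Step 12
Reactants: 18 3-(benzyloxy)-6-bromo-2-methoxybenzaldehyde; 19 butyl vinyl ether
Product: 22 5-(benzyloxy)-3-hydroxy-4-methoxy-2,3-dihydro-1H-inden-1-one (racemic), via aryl enol ether 20 (not isolated), via hydroxy ketal 21 (not isolated)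
Conditions: Pd(OAc)2 (cat.), dppp (cat.), Et3N, ethylene glycol, 115 °C; then 3 M aq. HCl, rt
Reagents that add atoms: water, O (ketone oxygen, on hydrolysis of 21; ethane-1,2-diol, OCCO, is carried by 21 only)
Why: Heck arylation–aldol annulation cascade established for 2-bromobenzaldehydes: the cationic Pd–dppp pathway favoured in ethylene glycol arylates the vinyl ether at its internal carbon to give 20, its enol ether carbon closes onto the neighbouring aldehyde, the glycol traps the oxocarbenium ion as ketal 21, and acid unmasks the ketone, the carbinol centre being formed racemic.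

Step 13
Reactants: 22 5-(benzyloxy)-3-hydroxy-4-methoxy-2,3-dihydro-1H-inden-1-one
Product: 23 5-(benzyloxy)-3-[(tert-butyldimethylsilyl)oxy]-4-methoxy-2,3-dihydro-1H-inden-1-one (racemic)
Conditions: TBSCl, imidazole, DMF, 0 °C to rt
Reagents that add atoms: tert-butyldimethylsilyl chloride, CC(C)(C)[Si](C)(C)Cl
Why: Standard silylation of a secondary alcohol with a weak base that should not trigger β-elimination of the aldol.

Step 14
Reactants: 14 2-(benzyloxy)-1-bromo-4,5-dimethoxy-7-methylnaphthalene; 23 5-(benzyloxy)-3-[(tert-butyldimethylsilyl)oxy]-4-methoxy-2,3-dihydro-1H-inden-1-one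
Product: 26 5-(benzyloxy)-1-[2-(benzyloxy)-4,5-dimethoxy-7-methylnaphthalen-1-yl]-3-[(tert-butyldimethylsilyl)oxy]-4-methoxy-2,3-dihydro-1H-inden-1-ol (racemic; OH cis to OTBS), via aryllithium 24 (not isolated), via arylcerium dichloride 25 (not isolated)
Conditions: 14, n-BuLi, THF, −78 °C; anhydrous CeCl3, −78 °C; then 23, −78 to −40 °C; aq. NH4Cl
Reagents that add atoms: none
Why: Bromine–lithium exchange and transmetalation give a weakly basic, oxophilic organocerium reagent whose 1,2-addition to easily enolised ketones is well established, so carbonyl attack should beat enolisation and loss of silanolate; approach anti to the C3 silyloxy group should set the carbinol centre, which the next step erases.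

Step 15
Reactants: 26 tertiary carbinol from step 14
Product: 27 tert-butyl({6-(benzyloxy)-3-[2-(benzyloxy)-4,5-dimethoxy-7-methylnaphthalen-1-yl]-7-methoxy-1H-inden-1-yl}oxy)dimethylsilane (racemic)
Conditions: PPTS (cat.), 4 Å molecular sieves, CH2Cl2, rt
Reagents that add atoms: none
Why: E1 dehydration: the carbinol ionises easily because the cation is benzylic to ring D (para benzyloxy) and to naphthyl A, the only β-hydrogens sit on C3' so the alkene can form only as C1'=C3', and the C4' silyl ether is safe because its ionisation would lead to an antiaromatic indenyl cation.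

Step 16
Reactants: 28 acetamidine hydrochloride
Product: 30 3-chloro-3-methyl-3H-diazirine (kept as a cold dilute pentane solution), via N,N'-dichloroacetamidine 29 (not isolated)
Conditions: aq. NaOCl (NaCl-saturated), LiCl, DMSO, 0 to 20 °C; swept with N2 through a drying tube into pentane at −78 °C, dark
Reagents that add atoms: sodium hypochlorite, [Na+].[O-]Cl; lithium chloride, [Li+].[Cl-] (chloride pool from which the C–Cl chlorine is drawn)
Why: Graham oxidation: double N-chlorination of the amidine, base-induced N–N closure and return of chloride to carbon give the chlorodiazirine, which is volatile and shock-sensitive and is therefore never concentrated.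

Step 17
Reactants: 27 3-aryl-1-silyloxyindene from step 15; 30 3-chloro-3-methyl-3H-diazirine
Product: 34 tert-butyl({7-(benzyloxy)-4-[2-(benzyloxy)-4,5-dimethoxy-7-methylnaphthalen-1-yl]-8-methoxy-3-methylnaphthalen-1-yl}oxy)dimethylsilane (racemic axis), via chloro(methyl)carbene 31 (not isolated), via chlorocyclopropane 32 (not isolated), via allyl cation chloride 33 (not isolated)
Conditions: 30 (about 8 equiv, in portions), anhydrous Na2CO3 (3 equiv), PhCF3–pentane (27 about 0.5 M), hν 365 nm LED, 0 °C; then 60 °C, 2 h
Reagents that add atoms: none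
Why: Proposed new method: photolysis of 30 expels N2 and gives singlet carbene 31, which adds in a concerted [2+1] fashion to C1'=C3', the only non-aromatic π bond, forming C1'–C2' and C2'–C3' in 32; disrotatory cyclopropyl-to-allyl opening with departure of the endo chloride then breaks the shared C1'–C3' bond, so ring C arises by cheletropic closure of a three-membered ring followed by electrocyclic expansion from five to six members, and cation 33 gives up the C4' proton to carbonate to leave aromatic 34. The closest known reaction types are the carbocyclic counterpart of the Ciamician–Dennstedt rearrangement (indenes to 2-halonaphthalenes by dihalocarbenes, to 2-arylnaphthalenes by aryl chlorodiazirines) and the cyclopropanation of simple alkenes by photogenerated chloro(methyl)carbene, the new element being an alkyl chlorocarbene that can destroy itself by a 1,2-hydrogen shift. The transient stereocentres of 32 should be set by approach anti to the C4' silyloxy group and by the smaller chlorine taking the endo position over the ring, which is the orientation that the opening requires; none survives, and the new C1–C1' axis forms racemic. Capture has to outrun rearrangement to vinyl chloride: the alkene is a styrene whose C1' is conjugated through C8a' to the para C6' benzyloxy group, the substrate is kept concentrated and cold (the addition is nearly barrierless, the shift is not) and 30 is fed in excess, while the short carbene lifetime should spare the slower-reacting electron-rich naphthalene rings. The C1'–naphthyl bond on a five-membered ring is expected to rotate far more freely than the axis of 34, so the rotamer that turns the peri C8–H instead of the C2 benzyloxy group toward the open face can carry the reaction. Strong and amine bases are excluded because they would move the double bond to C3'=C4' and misplace the inserted carbon, and if 33 lost the silyl group instead of the proton the outcome would be naphthol 35, the next compound in line.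

Step 18
Reactants: 34 silyl ether from step 17
Product: 35 7-(benzyloxy)-4-[2-(benzyloxy)-4,5-dimethoxy-7-methylnaphthalen-1-yl]-8-methoxy-3-methylnaphthalen-1-ol (racemic axis)
Conditions: Bu4NF, AcOH (1 equiv each), THF, 0 °C, Ar
Reagents that add atoms: none
Why: Fluoride-induced cleavage of the aryl silyl ether is driven by the Si–F bond and buffered with acetic acid so that the electron-rich naphtholate is not left exposed, while benzyl and methyl ethers are inert.

Step 19
Reactants: 35 bis(benzyl) ether from step 18
Product: 36 4-(2-hydroxy-4,5-dimethoxy-7-methylnaphthalen-1-yl)-8-methoxy-3-methylnaphthalene-1,7-diol (CNP0288130.0; racemic axis)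
Conditions: H2 (1 atm), Pd/C, EtOAc–MeOH, rt; filtration under Ar
Reagents that add atoms: none
Why: Catalytic hydrogenolysis of the two aryl benzyl ethers at one atmosphere leaves naphthalene rings and methyl ethers untouched and frees the oxidation-prone triol by filtration alone.

Compound list
1 | 3-methoxy-5-methylphenol | COc1cc(C)cc(O)c1 | starting material
2 | 3-methoxy-5-methylphenyl isopropylcarbamate | COc1cc(C)cc(OC(=O)NC(C)C)c1 | intermediate
3 | N-TBS derivative of 2 (not isolated) | COc1cc(C)cc(OC(=O)N(C(C)C)[Si](C)(C)C(C)(C)C)c1 | intermediate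
4 | N-TBS, 2-trimethylsilyl carbamate (not isolated) | COc1cc(C)cc(OC(=O)N(C(C)C)[Si](C)(C)C(C)(C)C)c1[Si](C)(C)C | intermediate
5 | 3-methoxy-5-methyl-2-(trimethylsilyl)phenyl isopropylcarbamate | COc1cc(C)cc(OC(=O)NC(C)C)c1[Si](C)(C)C | intermediate
6 | 3-methoxy-5-methyl-2-(trimethylsilyl)phenol (not isolated) | COc1cc(C)cc(O)c1[Si](C)(C)C | intermediate
7 | 3-methoxy-5-methyl-2-(trimethylsilyl)phenyl trifluoromethanesulfonate | COc1cc(C)cc(OS(=O)(=O)C(F)(F)F)c1[Si](C)(C)C | intermediate
8 | methyl acetoacetate | COC(=O)CC(C)=O | starting material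
9 | 3-methoxy-5-methylbenzyne (not isolated) | COC1=CC(C)=CC#C1 | intermediate
10 | methyl 2-(2-acetyl-3-methoxy-5-methylphenyl)acetate | COC(=O)Cc1cc(C)cc(OC)c1C(C)=O | intermediate
11 | 8-methoxy-6-methylnaphthalene-1,3-diol | COc1cc(C)cc2cc(O)cc(O)c12 | intermediate
12 | 3-(benzyloxy)-8-methoxy-6-methylnaphthalen-1-ol | COc1cc(C)cc2cc(OCc3ccccc3)cc(O)c12 | intermediate
13 | 3-(benzyloxy)-1,8-dimethoxy-6-methylnaphthalene | COc1cc(C)cc2cc(OCc3ccccc3)cc(OC)c12 | intermediate
14 | 2-(benzyloxy)-1-bromo-4,5-dimethoxy-7-methylnaphthalene | COc1cc(C)cc2c(Br)c(OCc3ccccc3)cc(OC)c12 | intermediate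
15 | 2,3-dihydroxybenzaldehyde | O=Cc1cccc(O)c1O | starting material
16 | 3-(benzyloxy)-2-hydroxybenzaldehyde | O=Cc1cccc(OCc2ccccc2)c1O | intermediate
17 | 3-(benzyloxy)-2-methoxybenzaldehyde | COc1c(C=O)cccc1OCc1ccccc1 | intermediate
18 | 3-(benzyloxy)-6-bromo-2-methoxybenzaldehyde | COc1c(OCc2ccccc2)ccc(Br)c1C=O | intermediate
19 | butyl vinyl ether | C=COCCCC | starting material
20 | 3-(benzyloxy)-6-(1-butoxyethenyl)-2-methoxybenzaldehyde (not isolated) | COc1c(OCc2ccccc2)ccc(C(=C)OCCCC)c1C=O | intermediate
21 | 5'-(benzyloxy)-4'-methoxy-2',3'-dihydrospiro[1,3-dioxolane-2,1'-inden]-3'-ol (racemic, not isolated) | COc1c(OCc2ccccc2)ccc2c1[C@H](O)CC21OCCO1 | intermediate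
22 | 5-(benzyloxy)-3-hydroxy-4-methoxy-2,3-dihydro-1H-inden-1-one (racemic, one enantiomer drawn) | COc1c(OCc2ccccc2)ccc2c1[C@H](O)CC2=O | intermediate
23 | 5-(benzyloxy)-3-[(tert-butyldimethylsilyl)oxy]-4-methoxy-2,3-dihydro-1H-inden-1-one (racemic) | COc1c(OCc2ccccc2)ccc2c1[C@H](O[Si](C)(C)C(C)(C)C)CC2=O | intermediate
24 | [2-(benzyloxy)-4,5-dimethoxy-7-methylnaphthalen-1-yl]lithium (not isolated) | [Li]c1c(OCc2ccccc2)cc(OC)c2c(OC)cc(C)cc12 | intermediate
25 | [2-(benzyloxy)-4,5-dimethoxy-7-methylnaphthalen-1-yl]cerium dichloride (not isolated) | Cl[Ce](Cl)c1c(OCc2ccccc2)cc(OC)c2c(OC)cc(C)cc12 | intermediate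
26 | 5-(benzyloxy)-1-(naphthyl A)-3-[(tert-butyldimethylsilyl)oxy]-4-methoxy-2,3-dihydro-1H-inden-1-ol (racemic; OH cis to OTBS, aryl trans) | COc1c(OCc2ccccc2)ccc2c1[C@H](O[Si](C)(C)C(C)(C)C)C[C@@]2(O)c1c(OCc2ccccc2)cc(OC)c2c(OC)cc(C)cc12 | intermediate
27 | tert-butyl({6-(benzyloxy)-3-(naphthyl A)-7-methoxy-1H-inden-1-yl}oxy)dimethylsilane (racemic, one enantiomer drawn) | COc1c(OCc2ccccc2)ccc2c1[C@H](O[Si](C)(C)C(C)(C)C)C=C2c1c(OCc2ccccc2)cc(OC)c2c(OC)cc(C)cc12 | intermediate
28 | acetamidine hydrochloride | CC(=N)N.Cl | starting material
29 | N,N'-dichloroacetamidine (not isolated) | CC(=NCl)NCl | intermediate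
30 | 3-chloro-3-methyl-3H-diazirine | CC1(Cl)N=N1 | intermediate
31 | chloro(methyl)carbene (not isolated) | C[C]Cl | intermediate
32 | chlorocyclopropane (not isolated): C2'(Cl)(CH3) bridges C1' and C3' of 27 on the face anti to OTBS, Cl endo over the five-membered ring, CH3 exo (racemic) | COc1c(OCc2ccccc2)ccc2c1[C@H](O[Si](C)(C)C(C)(C)C)[C@H]1[C@@](C)(Cl)[C@@]21c1c(OCc2ccccc2)cc(OC)c2c(OC)cc(C)cc12 | intermediate
33 | ring-expanded allyl cation C1'–C2'–C3' with C4'(H)OTBS, chloride ion pair (not isolated) | COc1c(OCc2ccccc2)ccc2c1[C@H](O[Si](C)(C)C(C)(C)C)C=C(C)[C+]2c1c(OCc2ccccc2)cc(OC)c2c(OC)cc(C)cc12.[Cl-] | intermediate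
34 | tert-butyl({7-(benzyloxy)-4-(naphthyl A)-8-methoxy-3-methylnaphthalen-1-yl}oxy)dimethylsilane (racemic axis) | COc1c(OCc2ccccc2)ccc2c(-c3c(OCc4ccccc4)cc(OC)c4c(OC)cc(C)cc34)c(C)cc(O[Si](C)(C)C(C)(C)C)c12 | intermediate
35 | 7-(benzyloxy)-4-(naphthyl A)-8-methoxy-3-methylnaphthalen-1-ol (racemic axis) | COc1c(OCc2ccccc2)ccc2c(-c3c(OCc4ccccc4)cc(OC)c4c(OC)cc(C)cc34)c(C)cc(O)c12 | intermediate
36 | 4-(2-hydroxy-4,5-dimethoxy-7-methylnaphthalen-1-yl)-8-methoxy-3-methylnaphthalene-1,7-diol (racemic axis) | COc1cc(C)cc2c(-c3c(C)cc(O)c4c(OC)c(O)ccc34)c(O)cc(OC)c12 | target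

Total steps: 19. Longest linear sequence: 13 (steps 1 to 8, 14, 15, 17, 18, 19).

Steps most likely to fail

1. Step 17.
- **Risk:** the carbene may rearrange by its 1,2-hydrogen shift faster than the hindered trisubstituted alkene captures it. The part of the adduct that carries chlorine exo may also resist opening.
- **Fallback (known chemistry):** it sets out from 27. Phenyl(tribromomethyl)mercury, PhHgCBr3 (1.5 equiv), with solid Na2CO3 in benzene at 80 °C releases dibromocarbene without any base in solution.
- **Why it should work:** this carbene cannot rearrange, and its adduct, the dibromocyclopropane F1, always holds one endo bromide. It should therefore open in the flask to the 3-bromonaphthalene silyl ether F2.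
- **Return to the route:** Negishi methylation (Me2Zn, PdCl2(dppf), dioxane, 70 °C) comes back at 34.
- **Sources to avoid:** alkoxide- or hydroxide-generated dihalocarbene is not used, since deprotonation at C4' would shift the indene double bond before the carbene arrives.

2. Step 14.
- **Risk:** enolisation of the β-silyloxy ketone followed by loss of silanolate may compete with the addition.
- **Fallback:** it sets out from 22 and uses 14. Mesylation and elimination (MsCl, Et3N, CH2Cl2, 0 °C) give the non-enolisable 5-(benzyloxy)-4-methoxy-1H-inden-1-one F3, which is used at once.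
- **Addition and transposition:** 1,2-addition of the same organocerium reagent gives the tertiary 1-arylinden-1-ol F4. Babler–Dauben oxidative transposition (pyridinium chlorochromate, [C5H5NH][CrO3Cl], CH2Cl2, rt) moves the oxygen to C4' and gives the 3-arylindenone F5.
- **Return to the route:** Luche reduction (NaBH4, CeCl3·7H2O, MeOH–THF, 0 °C) gives the indenol F6. Silylation (TBSCl, imidazole, CH2Cl2, 0 °C) comes back at 27.

3. Step 12.
- **Risk:** the internal/terminal selectivity of the Heck arylation may erode, the aldol closure onto the crowded aldehyde may stall, or the aldol may dehydrate in the hot medium.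
- **Fallback:** it sets out from 18. Aldol addition of the lithium enolate of N-methoxy-N-methylacetamide (LDA, THF, −78 °C) gives the β-hydroxy Weinreb amide F7. Silylation (TBSCl, imidazole, DMF) gives its silyl ether F8.
- **Return to the route:** Parham cyclisation (n-BuLi, THF, −90 °C; bromine–lithium exchange, then intramolecular acylation) closes the five-membered ring and comes back at 23, so step 13 is no longer needed.

Further compounds
F1 | step 17 | dibromocyclopropane: CBr2 bridges C1' and C3' of 27 on the face anti to OTBS (racemic) | COc1c(OCc2ccccc2)ccc2c1[C@H](O[Si](C)(C)C(C)(C)C)[C@H]1C(Br)(Br)[C@@]21c1c(OCc2ccccc2)cc(OC)c2c(OC)cc(C)cc12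
F2 | step 17 | tert-butyl({7-(benzyloxy)-3-bromo-4-(naphthyl A)-8-methoxynaphthalen-1-yl}oxy)dimethylsilane (racemic axis) | COc1c(OCc2ccccc2)ccc2c(-c3c(OCc4ccccc4)cc(OC)c4c(OC)cc(C)cc34)c(Br)cc(O[Si](C)(C)C(C)(C)C)c12
F3 | step 14 | 5-(benzyloxy)-4-methoxy-1H-inden-1-one | COc1c(OCc2ccccc2)ccc2c1C=CC2=O
F4 | step 14 | 5-(benzyloxy)-1-(naphthyl A)-4-methoxy-1H-inden-1-ol (racemic, one enantiomer drawn) | COc1c(OCc2ccccc2)ccc2c1C=C[C@@]2(O)c1c(OCc2ccccc2)cc(OC)c2c(OC)cc(C)cc12
F5 | step 14 | 6-(benzyloxy)-3-(naphthyl A)-7-methoxy-1H-inden-1-one | COc1c(OCc2ccccc2)ccc2c1C(=O)C=C2c1c(OCc2ccccc2)cc(OC)c2c(OC)cc(C)cc12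
F6 | step 14 | 6-(benzyloxy)-3-(naphthyl A)-7-methoxy-1H-inden-1-ol (racemic, one enantiomer drawn) | COc1c(OCc2ccccc2)ccc2c1[C@H](O)C=C2c1c(OCc2ccccc2)cc(OC)c2c(OC)cc(C)cc12
F7 | step 12 | 3-[3-(benzyloxy)-6-bromo-2-methoxyphenyl]-3-hydroxy-N-methoxy-N-methylpropanamide (racemic) | COc1c(OCc2ccccc2)ccc(Br)c1[C@H](O)CC(=O)N(C)OC
F8 | step 12 | 3-[3-(benzyloxy)-6-bromo-2-methoxyphenyl]-3-[(tert-butyldimethylsilyl)oxy]-N-methoxy-N-methylpropanamide (racemic) | COc1c(OCc2ccccc2)ccc(Br)c1[C@H](O[Si](C)(C)C(C)(C)C)CC(=O)N(C)OC
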